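Assumption: the SMILES has no stereocentre and no stereodefined double bond, so the target is treated as achiral; "prenyl" means 3-methylbut-2-en-1-yl and "1,1-dimethylallyl" means 2-methylbut-3-en-2-yl.

## The problem

Broussoflavonol E (20) is an achiral flavonol: ring A and the 4-pyranone ring C form a 3,5,7-trihydroxychromen-4-one, and ring B is attached at C2. With no stereocentre, every difficulty is one of position. Ring A carries a 1,1-dimethylallyl group at C8, a quaternary benzylic carbon between O1 and the 7-hydroxyl. Direct C-prenylation cannot deliver it, and C8 has to be distinguished from C6. Ring B is a pentasubstituted benzene: C2' bears a prenyl group, C3' and C4' are fused to a 2,2-dimethyldihydropyran (chroman) ring through C3'–CH2 and C4'–O, and C5' bears a hydroxyl. Both alkenes are acid-sensitive (the prenyl double bond protonates to a tertiary cation, and the vinyl group can close onto the 7-hydroxyl), and the chroman is a tertiary alkyl aryl ether. Hydrogenolysis, late strong Lewis acids and electrophilic oxidants are therefore excluded from the endgame. Closing ring C from a ring A ketone and a ring B aldehyde is classical, but a 5-oxygen and an ortho-substituted ring B make it less certain. The enabling feature is the chroman of ring B: its O4'–C(CH3)2–CH2–CH2–C3' unit is a phenol oxygen, one benzylic carbon and isobutene, which is the retron of an ortho-quinone methide [4+2] cycloaddition.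

## Retrosynthesis

**20 from 19.** The three aryl O–CH2OCH3 bonds are cut last. Methoxymethyl ethers survive KOH, alkaline H2O2, palladium catalysis and 190 °C, and leave in dilute acid. Methyl ethers would need BBr3 at the end and benzyl ethers would need hydrogenolysis; the alkenes tolerate neither. The forward step must remove three acetals without protonating either alkene.

**19 from 17.** Ring C is opened at O1–C2, and the C3–OH bond is removed with it, giving 2'-hydroxychalcone 17 (Algar–Flynn–Oyamada retron). The neighbouring cut, flavone first and C3 oxidation second, costs a step and normally uses a dioxirane, which would epoxidise both alkenes. The forward reaction must close the six-membered ring through the one free ring A hydroxyl, which sits next to the tert-alkyl group, and not the five-membered aurone ring.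

**17 from 16 and 10.** The Cα=Cβ bond is cut (Claisen–Schmidt). This divides the molecule into a ring A ketone 16 and a ring B aldehyde 10 of similar size, both stable to hydroxide. The forward step asks only for an E-enone.

**10 from 8 and 9; 8 from 7 from 6.** The C5–CH2 bond of the prenyl group (chroman numbering) is cut to aryl bromide 8 and prenylboronate 9. A Claisen route is not available because neither neighbour of this carbon carries an oxygen, so the bromine is carried from the first compound. The coupling must deliver the linear, not the reverse, prenyl isomer. The MOM ether of 8 goes back through phenol 7 to methyl ether 6, because the methyl group that differentiates the two ring B oxygens cannot be removed once alkenes are present.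

**6 from 3 and 4 through 5.** The chroman is cut at C4–C3 and O1–C2, giving ortho-quinone methide 5 and isobutene 4. Quinone methide 5 is the dehydration product of ortho-hydroxybenzyl alcohol 3. Acid-mediated chroman formation with isoprene would fail on a ring deactivated by the formyl group. A propargyl ether Claisen route needs three steps and a selective alkene reduction. The cycloaddition builds the ring in one step from a trisubstituted benzaldehyde and a gas. It must give only the 2,2-dimethyl regioisomer and must outrun self-condensation of 5.

**3 from 1 and 2.** The aryl–CH2OH bond is cut to 6-bromovanillin 1 and formaldehyde 2. Compound 1 has one free carbon ortho to its phenol, and its methyl ether ensures that only one quinone methide can form later.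

**16 from 15, 15 from 13 through 14, 13 from 11 and 12.** Two MOM groups are removed to give triol 15. Its quaternary C3–C bond is then cut by a retro-Claisen step through dienone 14 to the 4-O-prenyl ether 13. Ether 13 comes from 2,4,6-trihydroxyacetophenone 11 and prenyl bromide 12. Because 13 is symmetrical, both ortho carbons are the same and the para carbon is blocked by the acetyl group, so the rearrangement has one possible outcome. The position question is moved to the protection of 15, where the hydroxyl next to the tert-alkyl group must stay free.

## Roads not taken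

**Alternative 1:** ring A is cut across C8–C8a and C6–C7 into 3-ethoxycyclobut-2-en-1-one A2 and siloxyalkyne A3, which already carries the 1,1-dimethylallyl group.
- Forward key step: heating opens A2 to a vinylketene, which adds A3; ring opening, 6π closure and tautomerisation give phenol A1.
- Merits: the quaternary carbon arrives bonded to the alkyne, so its place between the free phenol (future O1) and the silyl ether (future 7-O) is fixed by connectivity. The three oxygens come out differentiated. On positional certainty this road is better than the chosen plan, which relies on a selective protection.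
- Weak points:
  - A3 needs several steps of its own.
  - A1 still lacks the C4 acyl carbon.
  - The silyl ether would not survive the hydroxide steps.
  - The 5-oxygen emerges as an ethyl ether, whose late cleavage needs a boron or aluminium halide that the alkenes and the chroman tolerate poorly.
  - Ring B is not addressed at all.
- Comparison: the chosen plan offers a three-step ring A from a commercial ketone, a rearrangement made unambiguous by symmetry, and one protecting group that leaves without Lewis acid.

**Alternative 2:** ring C is cut at C4a–C4 and O1–C2 into phloroglucinol A6 and the ring B α-(methoxymethoxy) β-ketoester A5.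
- Forward key step: the two are heated without catalyst to give 3-(methoxymethoxy)flavone A4.
- Merits: ring C forms with its 3-oxygen in place and no oxidant is used, so the aurone pathway cannot arise; symmetrical A6 removes any regiochemical question at ring closure. This is more direct than the chalcone oxidation, which is the least secure step of the chosen plan.
- Weak points:
  - The temperature of such condensations (well above 200 °C) is hard on MOM acetals in the presence of free phenols and on the prenyl group.
  - The ketone of A5 is hindered by the ortho-prenyl group.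
  - A4 has no 1,1-dimethylallyl group. It would have to come by O7-prenylation and Claisen rearrangement on the complete molecule, where C6 and C8 are both open and only a bias decides.
  - A5 would itself be made from aldehyde 10 in about three more steps, so the chroman problem remains.
- Comparison: the chosen plan installs the quaternary carbon early, on a small symmetrical molecule, and keeps all steps after union of the halves at or near room temperature.

**Alternative 3:** ring C is cut at O1–C8a, C4a–C4 and O1–C2 into aryne precursor A8 and the ring B arylpropiolic acid A9.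
- Forward key step: CsF releases 3,5-bis(methoxymethoxy)benzyne, which inserts into the C–O bond of the acid; the resulting ortho-hydroxyaryl ynone closes to flavone A7.
- Merits: this is the mildest ring C closure of all (fluoride, near room temperature) and is fully compatible with MOM ethers, the prenyl group and the chroman. The carboxylate should add at the aryne carbon remote from the 3-alkoxy group, which gives the right oxygen pattern.
- Weak points:
  - A7 lacks both the 3-hydroxyl and the C8 substituent.
  - C3 oxidation has to avoid dioxiranes.
  - The 1,1-dimethylallyl group would need a free 7-hydroxyl, but of the two MOM ethers it is the 5-ether, not the 7-ether, that is expected to cleave first.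
  - 5-Exo closure of the ynone to an aurone competes.
  - A8 takes about four steps, and A9 two or three from aldehyde 10.
- Comparison: the ring closure is gentler than the chosen one, but two functionalisations are deferred to the finished skeleton. The chosen plan has both in place before the halves meet.

None of the three touches the chroman of ring B; each would still need the quinone methide step or a substitute for it.

Key step: step 2

## Route

Step 1
Reactants: 1 6-bromovanillin (2-bromo-4-hydroxy-5-methoxybenzaldehyde); 2 formaldehyde
Product: 3 2-bromo-4-hydroxy-3-(hydroxymethyl)-5-methoxybenzaldehyde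
Conditions: aq. HCHO (37%, excess), NaOH, H2O, 45 °C; then AcOH
Reagents that add atoms: none
Why: Lederer–Manasse hydroxymethylation: the phenolate of 1 has a single unsubstituted ortho carbon (C3), so formaldehyde can enter at one site only. The para-formyl group slows the substitution but, as a vinylogous carboxylate, also protects the aldehyde from Cannizzaro chemistry; excess formaldehyde should suppress diarylmethane condensation.

Step 2
Reactants: 3 2-bromo-4-hydroxy-3-(hydroxymethyl)-5-methoxybenzaldehyde; 4 isobutene
Product: 6 5-bromo-8-methoxy-2,2-dimethylchroman-6-carbaldehyde, via o-quinone methide 5 (not isolated)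
Conditions: isobutene (large excess, condensed), toluene, sealed pressure vessel, 170 °C
Reagents that add atoms: none
Why: Thermal loss of water from ortho-hydroxybenzyl alcohol 3 through a hydrogen-bonded six-membered transition state should give ortho-quinone methide 5. Compound 5 is the 1-oxadiene of an inverse-electron-demand hetero-Diels–Alder reaction with isobutene as the 2π partner; the closest known reaction type is the thermal conversion of ortho-hydroxybenzyl alcohols and 1,1-disubstituted alkenes into 2,2-disubstituted chromans. The dihydropyran ring is closed by the intermolecular [4+2] cycloaddition itself, which forms C4–C3 and O1–C2 (chroman numbering) in one asynchronous event and is driven by re-aromatisation. No stereocentre is created, because C2 carries two methyl groups. The step needs regioselectivity: the exocyclic CH2 of 5, activated by the ring carbonyl and vinylogously by the formyl group, is the electrophilic end and bonds to the CH2 of isobutene, while the oxygen takes the carbon that best carries positive charge, so only the 2,2-dimethyl isomer is expected. Only the 4-hydroxyl of 3 is ortho to the CH2OH group and the 5-oxygen is capped as a methyl ether, so a single quinone methide can form. Self-condensation of 5 is held back by keeping 3 dilute in a large excess of the alkene; the bromide and the aldehyde are spectators.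

Step 3
Reactants: 6 5-bromo-8-methoxy-2,2-dimethylchroman-6-carbaldehyde
Product: 7 5-bromo-8-hydroxy-2,2-dimethylchroman-6-carbaldehyde
Conditions: BBr3 (3 equiv), CH2Cl2, −78 → 0 °C; then H2O
Reagents that add atoms: none
Why: Lewis-acid ether cleavage: bromide attacks the unhindered methyl carbon of the boron-complexed aryl methyl ether by SN2. The tertiary O–C bond of the chroman is tethered, so any ionisation there should simply reclose, and the aldehyde and aryl bromide tolerate BBr3 at low temperature.

Step 4
Reactants: 7 5-bromo-8-hydroxy-2,2-dimethylchroman-6-carbaldehyde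
Product: 8 5-bromo-8-(methoxymethoxy)-2,2-dimethylchroman-6-carbaldehyde
Conditions: MOMCl, i-Pr2NEt, CH2Cl2, 0 °C → rt
Reagents that add atoms: chloromethyl methyl ether (MOMCl), COCCl
Why: O-alkylation of the only phenol with an α-chloro ether (MOM ether formation); the acetal withstands every later basic, oxidative and palladium step.

Step 5
Reactants: 8 5-bromo-8-(methoxymethoxy)-2,2-dimethylchroman-6-carbaldehyde; 9 prenylboronic acid pinacol ester (4,4,5,5-tetramethyl-2-(3-methylbut-2-en-1-yl)-1,3,2-dioxaborolane)
Product: 10 8-(methoxymethoxy)-2,2-dimethyl-5-(3-methylbut-2-en-1-yl)chroman-6-carbaldehyde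
Conditions: PdCl2(IPent)(3-chloropyridine) (2 mol%), aq. KOH, THF, 65 °C
Reagents that add atoms: none
Why: Suzuki–Miyaura coupling of an aryl bromide with an allylic boronate; the ortho-formyl group speeds oxidative addition at the hindered bromide. The very bulky carbene IPent (1,3-bis[2,6-di(pentan-3-yl)phenyl]imidazol-2-ylidene) should steer reductive elimination to the unsubstituted terminus of the allyl–palladium intermediate, giving the linear prenyl arene.

Step 6
Reactants: 11 2,4,6-trihydroxyacetophenone; 12 prenyl bromide (1-bromo-3-methylbut-2-ene)
Product: 13 1-[2,6-dihydroxy-4-(3-methylbut-2-en-1-yloxy)phenyl]ethanone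
Conditions: K2CO3 (1 equiv), acetone, reflux
Reagents that add atoms: none
Why: Williamson etherification: the 4-hydroxyl is para to the acetyl group, the most acidic and not chelated, so one equivalent of base and halide should alkylate it in preference to the two hydrogen-bonded ortho hydroxyls.

Step 7
Reactants: 13 1-[2,6-dihydroxy-4-(3-methylbut-2-en-1-yloxy)phenyl]ethanone
Product: 15 1-[2,4,6-trihydroxy-3-(2-methylbut-3-en-2-yl)phenyl]ethanone, via cyclohexadienone 14 (not isolated)
Conditions: N,N-diethylaniline, 190 °C, Ar
Reagents that add atoms: none
Why: Aromatic Claisen rearrangement: the [3,3] shift delivers the tertiary carbon of the prenyl ether to the ortho carbon, giving dienone 14, which enolises to the phenol. The two ortho carbons are equivalent by symmetry and the para carbon carries the acetyl group, so no positional isomer and no productive para relay is possible. The basic amine solvent should keep acid-promoted follow-up reactions of the new ortho-(1,1-dimethylallyl)phenol slow.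

Step 8
Reactants: 15 1-[2,4,6-trihydroxy-3-(2-methylbut-3-en-2-yl)phenyl]ethanone
Product: 16 1-[2-hydroxy-4,6-bis(methoxymethoxy)-3-(2-methylbut-3-en-2-yl)phenyl]ethanone
Conditions: MOMCl (2.2 equiv), i-Pr2NEt, CH2Cl2, 0 °C → rt
Reagents that add atoms: chloromethyl methyl ether (MOMCl), COCCl
Why: Regioselective MOM ether formation: the 4-hydroxyl (para to the acetyl group) and the unhindered 6-hydroxyl should react. The 2-hydroxyl is pressed by the quaternary carbon into a hydrogen bond with the carbonyl and is both the least nucleophilic and the most shielded.

Step 9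
Reactants: 16 1-[2-hydroxy-4,6-bis(methoxymethoxy)-3-(2-methylbut-3-en-2-yl)phenyl]ethanone; 10 8-(methoxymethoxy)-2,2-dimethyl-5-(3-methylbut-2-en-1-yl)chroman-6-carbaldehyde
Product: 17 (E)-1-[2-hydroxy-4,6-bis(methoxymethoxy)-3-(2-methylbut-3-en-2-yl)phenyl]-3-[8-(methoxymethoxy)-2,2-dimethyl-5-(3-methylbut-2-en-1-yl)chroman-6-yl]prop-2-en-1-one
Conditions: KOH, EtOH/THF, rt
Reagents that add atoms: none
Why: Claisen–Schmidt condensation of a methyl ketone with a non-enolisable aldehyde; E1cB dehydration gives the conjugated E-enone, and all MOM ethers and both alkenes are inert to hydroxide.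

Step 10
Reactants: 17 the 2'-hydroxychalcone of step 9
Product: 19 3-hydroxy-5,7-bis(methoxymethoxy)-2-[8-(methoxymethoxy)-2,2-dimethyl-5-(3-methylbut-2-en-1-yl)chroman-6-yl]-8-(2-methylbut-3-en-2-yl)-4H-chromen-4-one, via trans-dihydroflavonol 18 (not isolated)
Conditions: 30% aq. H2O2, NaOH, MeOH/THF, 0 °C → rt
Reagents that add atoms: hydrogen peroxide, OO
Why: Algar–Flynn–Oyamada oxidation: the 2'-phenoxide adds to the β-carbon in a 6-endo oxa-Michael closure and the enolate is hydroxylated by peroxide to dihydroflavonol 18, which alkaline peroxide dehydrogenates to the flavonol. Hydroperoxide anion is a nucleophilic oxidant, so the two isolated alkenes should not be touched, and the only free ring A hydroxyl is the one next to the tert-alkyl group, which places that group at C8.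

Step 11
Reactants: 19 the tris(methoxymethyl) flavonol of step 10
Product: 20 broussoflavonol E
Conditions: 3 M aq. HCl, MeOH/THF, 45 °C
Reagents that add atoms: none
Why: Acid-catalysed acetal exchange of the three aryl MOM ethers with methanol; dilute acid at moderate temperature is chosen so that neither the trisubstituted prenyl alkene nor the vinyl group next to the 7-hydroxyl is protonated at a competitive rate.

## Compound list

1 | 6-bromovanillin (2-bromo-4-hydroxy-5-methoxybenzaldehyde) | O=Cc1cc(OC)c(O)cc1Br | starting material
2 | formaldehyde (37% aqueous solution) | C=O | starting material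
3 | 2-bromo-4-hydroxy-3-(hydroxymethyl)-5-methoxybenzaldehyde | O=Cc1cc(OC)c(O)c(CO)c1Br | intermediate
4 | isobutene (2-methylpropene) | CC(C)=C | starting material
5 | 2-bromo-5-methoxy-3-methylidene-4-oxocyclohexa-1,5-diene-1-carbaldehyde (o-quinone methide) | O=CC1=C(Br)C(=C)C(=O)C(OC)=C1 | intermediate (not isolated)
6 | 5-bromo-8-methoxy-2,2-dimethylchroman-6-carbaldehyde | O=Cc1cc(OC)c2c(c1Br)CCC(C)(C)O2 | intermediate
7 | 5-bromo-8-hydroxy-2,2-dimethylchroman-6-carbaldehyde | O=Cc1cc(O)c2c(c1Br)CCC(C)(C)O2 | intermediate
8 | 5-bromo-8-(methoxymethoxy)-2,2-dimethylchroman-6-carbaldehyde | O=Cc1cc(OCOC)c2c(c1Br)CCC(C)(C)O2 | intermediate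
9 | 4,4,5,5-tetramethyl-2-(3-methylbut-2-en-1-yl)-1,3,2-dioxaborolane (prenylboronic acid pinacol ester) | CC(C)=CCB1OC(C)(C)C(C)(C)O1 | starting material
10 | 8-(methoxymethoxy)-2,2-dimethyl-5-(3-methylbut-2-en-1-yl)chroman-6-carbaldehyde | O=Cc1cc(OCOC)c2c(c1CC=C(C)C)CCC(C)(C)O2 | intermediate
11 | 2,4,6-trihydroxyacetophenone | CC(=O)c1c(O)cc(O)cc1O | starting material
12 | prenyl bromide (1-bromo-3-methylbut-2-ene) | CC(C)=CCBr | starting material
13 | 1-[2,6-dihydroxy-4-(3-methylbut-2-en-1-yloxy)phenyl]ethanone | CC(=O)c1c(O)cc(OCC=C(C)C)cc1O | intermediate
14 | 4-acetyl-3,5-dihydroxy-6-(2-methylbut-3-en-2-yl)cyclohexa-2,4-dien-1-one (racemic) | CC(=O)C1=C(O)C(C(C)(C)C=C)C(=O)C=C1O | intermediate (not isolated)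
15 | 1-[2,4,6-trihydroxy-3-(2-methylbut-3-en-2-yl)phenyl]ethanone | CC(=O)c1c(O)cc(O)c(C(C)(C)C=C)c1O | intermediate
16 | 1-[2-hydroxy-4,6-bis(methoxymethoxy)-3-(2-methylbut-3-en-2-yl)phenyl]ethanone | CC(=O)c1c(O)c(C(C)(C)C=C)c(OCOC)cc1OCOC | intermediate
17 | (E)-1-[2-hydroxy-4,6-bis(methoxymethoxy)-3-(2-methylbut-3-en-2-yl)phenyl]-3-[8-(methoxymethoxy)-2,2-dimethyl-5-(3-methylbut-2-en-1-yl)chroman-6-yl]prop-2-en-1-one | O=C(/C=C/c1cc(OCOC)c2c(c1CC=C(C)C)CCC(C)(C)O2)c1c(O)c(C(C)(C)C=C)c(OCOC)cc1OCOC | intermediate
18 | trans-3-hydroxy-5,7-bis(methoxymethoxy)-2-[8-(methoxymethoxy)-2,2-dimethyl-5-(3-methylbut-2-en-1-yl)chroman-6-yl]-8-(2-methylbut-3-en-2-yl)chroman-4-one (racemic; the 2R,3R enantiomer is drawn) | O=C1c2c(OCOC)cc(OCOC)c(C(C)(C)C=C)c2O[C@H](c2cc(OCOC)c3c(c2CC=C(C)C)CCC(C)(C)O3)[C@H]1O | intermediate (not isolated)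
19 | 3-hydroxy-5,7-bis(methoxymethoxy)-2-[8-(methoxymethoxy)-2,2-dimethyl-5-(3-methylbut-2-en-1-yl)chroman-6-yl]-8-(2-methylbut-3-en-2-yl)-4H-chromen-4-one | C=CC(C)(C)c1c(OCOC)cc(OCOC)c2c(=O)c(O)c(-c3cc(OCOC)c4c(c3CC=C(C)C)CCC(C)(C)O4)oc12 | intermediate
20 | broussoflavonol E | C=CC(C)(C)c1c(O)cc(O)c2c(=O)c(O)c(-c3cc(O)c4c(c3CC=C(C)C)CCC(C)(C)O4)oc12 | target

## Step count and least certain steps

Total: 11 steps (five to aldehyde 10, three to ketone 16, three after their union). Longest linear sequence: 8 steps (1 → 3 → 6 → 7 → 8 → 10 → 17 → 19 → 20).

**Step 2 (key step).** The quinone methide may condense with itself faster than it is captured by a gaseous, only moderately nucleophilic alkene. Transfer of an allylic hydrogen of isobutene (an ene pathway) may also compete with cycloaddition. Fallback, from 1 back to 6: the phenol of 1 is alkylated with 3-chloro-3-methylbut-1-yne (K2CO3, KI, cat. CuI, acetone) to 2-bromo-5-methoxy-4-[(2-methylbut-3-yn-2-yl)oxy]benzaldehyde F1. Heating F1 in N,N-diethylaniline sets off the propargyl Claisen rearrangement, hydrogen shift and oxa-6π closure onto the only free ortho carbon, giving 5-bromo-8-methoxy-2,2-dimethyl-2H-chromene-6-carbaldehyde F2. Diimide (KO2CN=NCO2K, AcOH, MeOH) then saturates the C3=C4 bond without touching bromide or aldehyde and gives 6.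

**Step 1.** Substitution at a carbon flanked by bromine and the phenolate, on a ring deactivated by the formyl group, may be sluggish, and the product may condense with unreacted phenolate. Fallback, from 1 back to 3: boron-templated ortho-hydroxymethylation with PhB(OH)2 and paraformaldehyde (cat. propionic acid, toluene, reflux with water removal) delivers formaldehyde intramolecularly and holds the product as 5-bromo-8-methoxy-2-phenyl-4H-1,3,2-benzodioxaborinine-6-carbaldehyde F3, which cannot condense further. Transesterification of F3 with propane-1,3-diol releases 3.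

**Step 5.** The aryl group may be transferred to the substituted terminus of the allyl–palladium intermediate (reverse prenylation), and protodeboronation may outpace coupling at the doubly ortho-substituted bromide. Fallback, from 8 back to 10: coupling with allylboronic acid pinacol ester (Pd(PPh3)4, CsF, THF, reflux), which has no regiochemical ambiguity, gives 5-allyl-8-(methoxymethoxy)-2,2-dimethylchroman-6-carbaldehyde F4. Cross-metathesis of F4 with 2-methylbut-2-ene using the second-generation Grubbs catalyst RuCl2(=CHPh)(H2IMes)(PCy3) converts the allyl group into the prenyl group of 10.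

**Step 8.** Protection may occur at the wrong ortho hydroxyl or at all three; that would move the free hydroxyl away from the tert-alkyl group and lead to the 6-substituted flavonol. Fallback, from 13 back to 16: one of the two equivalent hydroxyls of 13 is protected (MOMCl, 1 equiv, i-Pr2NEt) to give 1-[2-hydroxy-6-(methoxymethoxy)-4-(3-methylbut-2-en-1-yloxy)phenyl]ethanone F5. Claisen rearrangement of F5 (N,N-diethylaniline, 190 °C) is directed by the chelated 2-hydroxyl to the carbon between the two oxygens and gives 1-[2,4-dihydroxy-6-(methoxymethoxy)-3-(2-methylbut-3-en-2-yl)phenyl]ethanone F6. Protection of the non-chelated 4-hydroxyl of F6 gives 16. The positional decision is thereby moved from an O-alkylation to the C–C bond formation.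

**Step 10.** The 6'-alkoxy group and the ortho-substituted ring B may divert the oxidation toward five-membered ring closure at the α-carbon (aurone formation). Fallback, from 17 back to 19: oxidative cyclisation of 17 with catalytic iodine in DMSO gives 5,7-bis(methoxymethoxy)-2-[8-(methoxymethoxy)-2,2-dimethyl-5-(3-methylbut-2-en-1-yl)chroman-6-yl]-8-(2-methylbut-3-en-2-yl)-4H-chromen-4-one F7. Lithiation of F7 at C3 with LiN(i-Pr)2 at −78 °C, trapping with B(OMe)3 and oxidation of the boronate with H2O2 installs the 3-hydroxyl and gives 19. No electrophilic oxidant meets the alkenes.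

**Step 11.** During acetal cleavage the prenyl double bond may be protonated and add solvent, and the 7-hydroxyl may add to the neighbouring vinyl group under acid catalysis. Fallback, from 19 back to 20: TMSOTf with 2,2'-bipyridyl in MeCN at 0 °C exchanges each aryl MOM ether for a trimethylsilyl ether under buffered, aprotic conditions and silylates the 3-hydroxyl, giving 3,5,7-tris(trimethylsilyloxy)-2-[2,2-dimethyl-5-(3-methylbut-2-en-1-yl)-8-(trimethylsilyloxy)chroman-6-yl]-8-(2-methylbut-3-en-2-yl)-4H-chromen-4-one F8. Aqueous methanol at room temperature hydrolyses the silyl ethers of F8 to 20.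

## Further compounds

F1 | step 2 | 2-bromo-5-methoxy-4-[(2-methylbut-3-yn-2-yl)oxy]benzaldehyde | O=Cc1cc(OC)c(OC(C)(C)C#C)cc1Br
F2 | step 2 | 5-bromo-8-methoxy-2,2-dimethyl-2H-chromene-6-carbaldehyde | O=Cc1cc(OC)c2c(c1Br)C=CC(C)(C)O2
F3 | step 1 | 5-bromo-8-methoxy-2-phenyl-4H-1,3,2-benzodioxaborinine-6-carbaldehyde | O=Cc1cc(OC)c2OB(c3ccccc3)OCc2c1Br
F4 | step 5 | 5-allyl-8-(methoxymethoxy)-2,2-dimethylchroman-6-carbaldehyde | O=Cc1cc(OCOC)c2c(c1CC=C)CCC(C)(C)O2
F5 | step 8 | 1-[2-hydroxy-6-(methoxymethoxy)-4-(3-methylbut-2-en-1-yloxy)phenyl]ethanone | CC(=O)c1c(O)cc(OCC=C(C)C)cc1OCOC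
F6 | step 8 | 1-[2,4-dihydroxy-6-(methoxymethoxy)-3-(2-methylbut-3-en-2-yl)phenyl]ethanone | CC(=O)c1c(O)c(C(C)(C)C=C)c(O)cc1OCOC
F7 | step 10 | 5,7-bis(methoxymethoxy)-2-[8-(methoxymethoxy)-2,2-dimethyl-5-(3-methylbut-2-en-1-yl)chroman-6-yl]-8-(2-methylbut-3-en-2-yl)-4H-chromen-4-one | C=CC(C)(C)c1c(OCOC)cc(OCOC)c2c(=O)cc(-c3cc(OCOC)c4c(c3CC=C(C)C)CCC(C)(C)O4)oc12
F8 | step 11 | 3,5,7-tris(trimethylsilyloxy)-2-[2,2-dimethyl-5-(3-methylbut-2-en-1-yl)-8-(trimethylsilyloxy)chroman-6-yl]-8-(2-methylbut-3-en-2-yl)-4H-chromen-4-one | C=CC(C)(C)c1c(O[Si](C)(C)C)cc(O[Si](C)(C)C)c2c(=O)c(O[Si](C)(C)C)c(-c3cc(O[Si](C)(C)C)c4c(c3CC=C(C)C)CCC(C)(C)O4)oc12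
A1 | alternative 1 | 5-ethoxy-2-(2-methylbut-3-en-2-yl)-3-(triisopropylsilyloxy)phenol | CCOc1cc(O)c(C(C)(C)C=C)c(O[Si](C(C)C)(C(C)C)C(C)C)c1
A2 | alternative 1 | 3-ethoxycyclobut-2-en-1-one | CCOC1=CC(=O)C1
A3 | alternative 1 | [(3,3-dimethylpent-4-en-1-yn-1-yl)oxy]triisopropylsilane | C=CC(C)(C)C#CO[Si](C(C)C)(C(C)C)C(C)C
A4 | alternative 2 | 5,7-dihydroxy-3-(methoxymethoxy)-2-[8-(methoxymethoxy)-2,2-dimethyl-5-(3-methylbut-2-en-1-yl)chroman-6-yl]-4H-chromen-4-one | Oc1cc(O)c2c(=O)c(OCOC)c(-c3cc(OCOC)c4c(c3CC=C(C)C)CCC(C)(C)O4)oc2c1
A5 | alternative 2 | ethyl 2-(methoxymethoxy)-3-[8-(methoxymethoxy)-2,2-dimethyl-5-(3-methylbut-2-en-1-yl)chroman-6-yl]-3-oxopropanoate (racemic) | CCOC(=O)C(OCOC)C(=O)c1cc(OCOC)c2c(c1CC=C(C)C)CCC(C)(C)O2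
A6 | alternative 2 | phloroglucinol (benzene-1,3,5-triol) | Oc1cc(O)cc(O)c1
A7 | alternative 3 | 5,7-bis(methoxymethoxy)-2-[8-(methoxymethoxy)-2,2-dimethyl-5-(3-methylbut-2-en-1-yl)chroman-6-yl]-4H-chromen-4-one | COCOc1cc(OCOC)c2c(=O)cc(-c3cc(OCOC)c4c(c3CC=C(C)C)CCC(C)(C)O4)oc2c1
A8 | alternative 3 | 3,5-bis(methoxymethoxy)-2-(trimethylsilyl)phenyl trifluoromethanesulfonate | COCOc1cc(OCOC)c([Si](C)(C)C)c(OS(=O)(=O)C(F)(F)F)c1
A9 | alternative 3 | 3-[8-(methoxymethoxy)-2,2-dimethyl-5-(3-methylbut-2-en-1-yl)chroman-6-yl]prop-2-ynoic acid | OC(=O)C#Cc1cc(OCOC)c2c(c1CC=C(C)C)CCC(C)(C)O2
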